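**Retrosynthetic overview**

1. The target is (2S)-naringenin joined 3'→3''' to (2R,3R)-aromadendrin, and the halves differ only by the C3'' hydroxyl. The last disconnections are therefore the six benzyl ethers and that C3''–O bond (Rubottom oxidation, trans to the C2'' aryl), leading back to the C2-symmetric (2S,2''S)-hexa-O-benzyl-3',3'''-binaringenin.
2. Both rings C are then cut at O1–C8a and C2–C3, a formal hetero-Diels–Alder retron. This gives a biaryl dialdehyde and two molecules of a 1-(2-fluoroaryl)vinyl silyl ether, a benzo-fused Danishefsky-type diene in which fluorine stands for the methoxy leaving group.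
3. Enabling feature: O1–C8a=C4a–C4=O, spanning rings C and A, is a vinylogous ester. C8a lies ortho to the C4 acyl carbon and meta to O5 and O7, so a fluorine on C8a is displaced by the C2 oxygen (SNAr). The C2–O bond is never broken, so the aldol stereocentre becomes C2 with retention.
4. Ring order: rings A and B are bought as benzenes; the 3',3''' biaryl bond is made first (nickel homocoupling); both rings C are closed together in the key step; C3'' hydroxylation and hydrogenolysis come last.

Key step: step 5

Assumption: the sense of induction of the tryptophan-derived oxazaborolidinone is taken from its benzaldehyde/acetophenone enol silane model; the enantiomer named in step 5 is the one meant to give Si-face attack (S carbinol), and its antipode is used if the sense is the reverse.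

**Route**

Step 1
Reactants: 1 4-(benzyloxy)-3-bromobenzaldehyde (two molecules)
Product: 2 6,6'-bis(benzyloxy)biphenyl-3,3'-dicarbaldehyde
Conditions: NiCl2(PPh3)2 (10 mol%), Zn, Et4NI, THF, 50 °C
Reagents that add atoms: none
Why: Nickel-catalysed reductive (Ullmann-type) homocoupling, in which zerovalent nickel formed by zinc inserts into the C–Br bond and two aryl groups are joined by reductive elimination with the aldehyde and benzyl ether tolerated, so that the biaryl bond exists before any stereocentre does.

Step 2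
Reactants: 3 5-fluororesorcinol
Product: 4 1-(2-fluoro-4,6-dihydroxyphenyl)ethanone
Conditions: AcOH, ZnCl2, 140 °C
Reagents that add atoms: acetic acid, CC(=O)O
Why: Nencki (Friedel–Crafts) acylation, which should occur at the carbon ortho to one hydroxyl and para to the other (next to fluorine) and not at the more hindered carbon between the two hydroxyls, as in the acylation of resorcinol itself.

Step 3
Reactants: 4 1-(2-fluoro-4,6-dihydroxyphenyl)ethanone
Product: 5 1-[2,4-bis(benzyloxy)-6-fluorophenyl]ethanone
Conditions: BnBr (2.5 equiv), K2CO3, DMF, 60 °C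
Reagents that add atoms: benzyl bromide, BrCc1ccccc1
Why: Williamson etherification (SN2 of both phenoxides on benzyl bromide), with warming needed for the hydrogen-bonded ortho hydroxyl and with the acyl-deactivated phenoxides too weakly nucleophilic to displace the aryl fluoride.

Step 4
Reactants: 5 1-[2,4-bis(benzyloxy)-6-fluorophenyl]ethanone
Product: 6 {1-[2,4-bis(benzyloxy)-6-fluorophenyl]vinyloxy}trimethylsilane
Conditions: TMSOTf, Et3N, CH2Cl2, 0 °C
Reagents that add atoms: trimethylsilyl trifluoromethanesulfonate, C[Si](C)(C)OS(=O)(=O)C(F)(F)F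
Why: Soft enolisation (O-silylation by TMSOTf, then deprotonation of the methyl group by Et3N) gives the only possible enol silane without a free enolate that could attack the aryl fluoride.

Step 5
Reactants: 2 6,6'-bis(benzyloxy)biphenyl-3,3'-dicarbaldehyde; 6 {1-[2,4-bis(benzyloxy)-6-fluorophenyl]vinyloxy}trimethylsilane (2.4 equiv)
Product: 8 (2S,2''S)-hexa-O-benzyl-3',3'''-binaringenin, via bis-silyl aldol 7 (not isolated)
Conditions: B-n-butyl-N-tosyl-(R)-tryptophan oxazaborolidinone (40 mol%), EtCN/CH2Cl2, −78 °C; then Bu4N[Ph3SiF2] (0.6 equiv), THF, −78 to 0 °C, one pot; pH 7 buffer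
Reagents that add atoms: none
Why: Proposed new method: the chiral boron Lewis acid activates each formyl group and enol silane 6 adds to its Si face with silyl transfer (Mukaiyama aldol) to give 7; fluoride then unmasks each C2 alkoxide, which adds to the fluorine-bearing carbon ortho to the ketone (Meisenheimer adduct stabilised by the C4 carbonyl) and expels fluoride, which desilylates the next silyl ether, so that fluorine and silicon leave together as Me3SiF. The closest known reactions are the aldol–cyclisation mode of the Danishefsky-diene hetero-Diels–Alder synthesis of 2-aryl-2,3-dihydropyran-4-ones and the fluoride-catalysed SNAr etherification of silyl ethers with activated aryl fluorides; here the C4a=C8a arene bond and fluoride replace the enol ether bond and methoxide of the diene, a combination not yet shown for enantioselective flavanone synthesis. Each ring C closes by a six-membered addition–elimination at C8a (6-endo-trig when counted on the C4a=C8a bond, the mode by which Danishefsky aldol adducts close), and the two closures are independent. Both C2 stereocentres are set by the catalyst in the aldol stage and are carried through with retention because the C2–O bond is never broken; two independent inductions should enrich the C2-symmetric (S,S) product at the expense of a meso isomer. The step needs O-arylation to outrun retro-aldol and E1cB dehydration of the aldolate, and to occur at C–F and not at C–OBn: ortho-acyl activation, fluoride as the far better SNAr leaving group, the meta (non-deactivating) position of both benzyloxy groups relative to C8a, the six-membered transition state and the low stationary alkoxide concentration of the fluoride relay are expected to secure this.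

Step 6
Reactants: 8 (2S,2''S)-hexa-O-benzyl-3',3'''-binaringenin
Product: 11 hexa-O-benzyl (2S)-naringenin-(3'→3''')-(2R,3R)-aromadendrin, via mono-enol silane 9 (not isolated), via 3-silyloxy ketone 10 (not isolated)
Conditions: TMSOTf (1.0 equiv), Et3N, CH2Cl2, −20 °C; hexane, filter, concentrate; mCPBA, CH2Cl2, −20 °C; 1 M HCl, THF, 0 °C
Reagents that add atoms: meta-chloroperbenzoic acid, OOC(=O)c1cccc(Cl)c1
Why: Rubottom oxidation used as a desymmetrisation, in which one equivalent of TMSOTf converts on average one of the two equivalent, remote C3 methylene groups into its enol silane, the peracid epoxidises that C3=C4 bond on the face anti to the C2 aryl group, and silyl migration followed by acid hydrolysis leaves the C3 hydroxyl trans to the aryl group (substrate control, 2R,3R), so that a statistical mixture is expected from which 11 is separated while unreacted 8 is recycled.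

Step 7
Reactants: 11 hexa-O-benzyl (2S)-naringenin-(3'→3''')-(2R,3R)-aromadendrin
Product: 12 (2S)-naringenin-(3'→3''')-(2R,3R)-aromadendrin (target)
Conditions: H2 (1 atm), Pd/C, EtOAc/MeOH, rt
Reagents that add atoms: none
Why: Catalytic hydrogenolysis of six aryl benzyl ethers, which should be much faster than cleavage of the cyclic benzylic O1–C2 bonds and touches no stereocentre.

**Compound list**

1 | 4-(benzyloxy)-3-bromobenzaldehyde | O=Cc1ccc(OCc2ccccc2)c(Br)c1 | starting material
2 | 6,6'-bis(benzyloxy)biphenyl-3,3'-dicarbaldehyde | O=Cc1ccc(OCc2ccccc2)c(c1)-c1cc(C=O)ccc1OCc1ccccc1 | intermediate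
3 | 5-fluororesorcinol (5-fluorobenzene-1,3-diol) | Oc1cc(O)cc(F)c1 | starting material
4 | 1-(2-fluoro-4,6-dihydroxyphenyl)ethanone | CC(=O)c1c(O)cc(O)cc1F | intermediate
5 | 1-[2,4-bis(benzyloxy)-6-fluorophenyl]ethanone | CC(=O)c1c(OCc2ccccc2)cc(OCc2ccccc2)cc1F | intermediate
6 | {1-[2,4-bis(benzyloxy)-6-fluorophenyl]vinyloxy}trimethylsilane | C=C(O[Si](C)(C)C)c1c(OCc2ccccc2)cc(OCc2ccccc2)cc1F | intermediate
7 | bis-silyl aldol: 3,3'-[6,6'-bis(benzyloxy)biphenyl-3,3'-diyl]bis{(3S)-1-[2,4-bis(benzyloxy)-6-fluorophenyl]-3-(trimethylsilyloxy)propan-1-one} | C(c1ccccc1)Oc1ccc(cc1-c1cc(ccc1OCc1ccccc1)[C@@H](O[Si](C)(C)C)CC(=O)c1c(OCc2ccccc2)cc(OCc2ccccc2)cc1F)[C@@H](O[Si](C)(C)C)CC(=O)c1c(OCc2ccccc2)cc(OCc2ccccc2)cc1F | intermediate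
8 | (2S,2''S)-hexa-O-benzyl-3',3'''-binaringenin: 2,2'-[6,6'-bis(benzyloxy)biphenyl-3,3'-diyl]bis[(2S)-5,7-bis(benzyloxy)chroman-4-one] | C(c1ccccc1)Oc1ccc(cc1-c1cc(ccc1OCc1ccccc1)[C@@H]1CC(=O)c2c(OCc3ccccc3)cc(OCc3ccccc3)cc2O1)[C@@H]1CC(=O)c2c(OCc3ccccc3)cc(OCc3ccccc3)cc2O1 | intermediate
9 | mono-enol silane of 8: one unit as (2S)-5,7-bis(benzyloxy)-4-(trimethylsilyloxy)-2H-chromene, the other unit unchanged | C(c1ccccc1)Oc1ccc(cc1-c1cc(ccc1OCc1ccccc1)[C@@H]1C=C(O[Si](C)(C)C)c2c(OCc3ccccc3)cc(OCc3ccccc3)cc2O1)[C@@H]1CC(=O)c2c(OCc3ccccc3)cc(OCc3ccccc3)cc2O1 | intermediate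
10 | 3-silyloxy ketone: 3''-O-trimethylsilyl ether of 11, with a (2R,3R)-3-(trimethylsilyloxy)chroman-4-one unit and a (2S)-chroman-4-one unit | C(c1ccccc1)Oc1ccc(cc1-c1cc(ccc1OCc1ccccc1)[C@@H]1[C@@H](O[Si](C)(C)C)C(=O)c2c(OCc3ccccc3)cc(OCc3ccccc3)cc2O1)[C@@H]1CC(=O)c2c(OCc3ccccc3)cc(OCc3ccccc3)cc2O1 | intermediate
11 | hexa-O-benzyl target: (2R,3R)-5,7-bis(benzyloxy)-2-{4-(benzyloxy)-3-[2-(benzyloxy)-5-((2S)-5,7-bis(benzyloxy)-4-oxochroman-2-yl)phenyl]phenyl}-3-hydroxychroman-4-one | C(c1ccccc1)Oc1ccc(cc1-c1cc(ccc1OCc1ccccc1)[C@@H]1[C@@H](O)C(=O)c2c(OCc3ccccc3)cc(OCc3ccccc3)cc2O1)[C@@H]1CC(=O)c2c(OCc3ccccc3)cc(OCc3ccccc3)cc2O1 | intermediate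
12 | (2S)-naringenin-(3'→3''')-(2R,3R)-aromadendrin (CNP0201582.1) | O=C1C[C@@H](c2ccc(O)c(-c3cc([C@H]4Oc5cc(O)cc(O)c5C(=O)[C@@H]4O)ccc3O)c2)Oc2cc(O)cc(O)c21 | target

**Step count and risks**

Total steps: 7. Longest linear sequence: 6 steps (3 → 4 → 5 → 6 → 8 → 11 → 12).

Steps most likely to fail:

Step 5 (the proposed new method). Retro-aldol or E1cB dehydration of the unmasked aldolate may outrun O-arylation, or facial selectivity may be poor with the hindered, di-ortho-substituted enol silane. The fallback uses known chemistry and moves the stereochemical problem behind the ring closure; it sets out from 2 and 5 and comes back at 8. The lithium enolate of 5 (LiN(iPr)2, THF, −78 °C) is added to 2 to give the stereorandom bis(β-hydroxy ketone) F1. Dess–Martin oxidation gives the bis(1,3-diketone) F2. K2CO3 in DMF at 80 °C closes both pyranone rings by SNAr of the enolate oxygen on the C–F carbon, the same O1–C8a bond and a known route from 2-fluorophenyl 1,3-diketones to flavones, to give the bis-flavone F3. Copper hydride-catalysed enantioselective conjugate reduction (Cu(OAc)2, the DTBM-SEGPHOS enantiomer that gives 2S, (EtO)2MeSiH, t-BuOH, toluene), a reaction type known for 2-substituted chromones, then sets both C2 centres and returns to 8.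

Step 6. Under- and over-conversion are inherent in a statistical monofunctionalisation and make the separation laborious, and Lewis-acid-induced opening of ring C during enolisation may occur. The fallback is a non-statistical, convergent route that sets out from 1 and 6 and comes back at 11. The step 5 protocol applied to the monoaldehyde 1 should give, through the silyl aldol F4, the (S)-bromoflavanone F5. One portion of F5 is taken through the Rubottom sequence to full conversion (excess TMSOTf/Et3N, then mCPBA, then HCl), via the enol silane F6 and the 3-silyloxy ketone F7, to the (2R,3R)-bromodihydroflavonol F8. The other portion is borylated (B2pin2, PdCl2(dppf), KOAc, dioxane, 80 °C) to the pinacol boronate F9. Suzuki–Miyaura coupling of F8 with F9 (Pd(OAc)2, SPhos, K3PO4, toluene/H2O, 60 °C) forms the 3',3''' bond and gives 11. The price is a base-mediated coupling on two flavanoids prone to ring opening, which is why this order is not the first choice.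

Step 7. Over-reduction may occur: hydrogenolysis of the benzylic O1–C2 bonds or reduction of the C4 ketones, alongside incomplete removal of six benzyl groups. The fallback sets out from 11 and comes back at 12 without hydrogen: BCl3 with pentamethylbenzene as benzyl cation scavenger, CH2Cl2, −78 °C (Lewis-acid dealkylation in place of reduction). It makes no new compound.

**Further compounds**

F1 | step 5 | 3,3'-[6,6'-bis(benzyloxy)biphenyl-3,3'-diyl]bis{1-[2,4-bis(benzyloxy)-6-fluorophenyl]-3-hydroxypropan-1-one}, stereoisomer mixture | C(c1ccccc1)Oc1ccc(cc1-c1cc(ccc1OCc1ccccc1)C(O)CC(=O)c1c(OCc2ccccc2)cc(OCc2ccccc2)cc1F)C(O)CC(=O)c1c(OCc2ccccc2)cc(OCc2ccccc2)cc1F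
F2 | step 5 | 1,1'-[6,6'-bis(benzyloxy)biphenyl-3,3'-diyl]bis{3-[2,4-bis(benzyloxy)-6-fluorophenyl]propane-1,3-dione} | C(c1ccccc1)Oc1ccc(cc1-c1cc(ccc1OCc1ccccc1)C(=O)CC(=O)c1c(OCc2ccccc2)cc(OCc2ccccc2)cc1F)C(=O)CC(=O)c1c(OCc2ccccc2)cc(OCc2ccccc2)cc1F
F3 | step 5 | 2,2'-[6,6'-bis(benzyloxy)biphenyl-3,3'-diyl]bis[5,7-bis(benzyloxy)-4H-chromen-4-one] (hexa-O-benzyl bis-flavone) | C(c1ccccc1)Oc1ccc(cc1-c1cc(ccc1OCc1ccccc1)-c1cc(=O)c2c(OCc3ccccc3)cc(OCc3ccccc3)cc2o1)-c1cc(=O)c2c(OCc3ccccc3)cc(OCc3ccccc3)cc2o1
F4 | step 6 | (3S)-3-[4-(benzyloxy)-3-bromophenyl]-1-[2,4-bis(benzyloxy)-6-fluorophenyl]-3-(trimethylsilyloxy)propan-1-one | O=C(C[C@H](O[Si](C)(C)C)c1ccc(OCc2ccccc2)c(Br)c1)c1c(OCc2ccccc2)cc(OCc2ccccc2)cc1F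
F5 | step 6 | (2S)-5,7-bis(benzyloxy)-2-[4-(benzyloxy)-3-bromophenyl]chroman-4-one | O=C1C[C@@H](c2ccc(OCc3ccccc3)c(Br)c2)Oc2cc(OCc3ccccc3)cc(OCc3ccccc3)c21
F6 | step 6 | (2S)-5,7-bis(benzyloxy)-2-[4-(benzyloxy)-3-bromophenyl]-4-(trimethylsilyloxy)-2H-chromene | C[Si](C)(C)OC1=C[C@@H](c2ccc(OCc3ccccc3)c(Br)c2)Oc2cc(OCc3ccccc3)cc(OCc3ccccc3)c21
F7 | step 6 | (2R,3R)-5,7-bis(benzyloxy)-2-[4-(benzyloxy)-3-bromophenyl]-3-(trimethylsilyloxy)chroman-4-one | Brc1cc([C@H]2Oc3cc(OCc4ccccc4)cc(OCc4ccccc4)c3C(=O)[C@@H]2O[Si](C)(C)C)ccc1OCc1ccccc1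
F8 | step 6 | (2R,3R)-5,7-bis(benzyloxy)-2-[4-(benzyloxy)-3-bromophenyl]-3-hydroxychroman-4-one | Brc1cc([C@H]2Oc3cc(OCc4ccccc4)cc(OCc4ccccc4)c3C(=O)[C@@H]2O)ccc1OCc1ccccc1
F9 | step 6 | (2S)-5,7-bis(benzyloxy)-2-[4-(benzyloxy)-3-(4,4,5,5-tetramethyl-1,3,2-dioxaborolan-2-yl)phenyl]chroman-4-one | O=C1C[C@@H](c2ccc(OCc3ccccc3)c(B3OC(C)(C)C(C)(C)O3)c2)Oc2cc(OCc3ccccc3)cc(OCc3ccccc3)c21
F0 | step 7 | none | none
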